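**Retrosynthetic overview**

- Floranol is opened last at its two methoxymethyl ethers and, before that, at the C8–prenyl bond, which is traced back through a Claisen–Cope relay to a prenyl ether on O5.
- The C2–C1' bond (ring B to ring C) and the C3–O bond are cut together, which leads to an achiral 5-prenyloxy-6-methoxy-7-(methoxymethoxy)chromone and a 2-(methoxymethoxy)phenylzinc reagent.
- Ring A is bought as 2-methoxyresorcinol and dressed, ring C is closed as the flat pyranone (O1–C2 bond, step 4), ring B is attached in the key step, and no ring forms afterwards.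
- Feature on which this rests: both stereocentres lie on the C2–C3 edge of ring C, with C2 β to the C4 carbonyl and bearing only the 2-hydroxyphenyl ring B. Ring A is fully substituted, its C8 prenyl group para to the C5 oxygen and the ortho carbon C6 between them blocked by the methoxy group.

Key step: step 9

Assumption: (S)-BINAP is taken as the ligand antipode that places the aryl group on the required face of C2, by analogy with rhodium–BINAP arylation of cyclohexenone and of 4-quinolones. This is to be checked on the first sample of 18, and (R)-BINAP used if the sense is reversed. Flavonoid numbering is used throughout (O1, C2, C3, C4, C4a, C5–C8, C8a; ring B atoms primed).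

**Route**

Step 1
Reactants: 1 2-methoxybenzene-1,3-diol
Product: 2 2-methoxy-1,3-di(propan-2-yloxy)benzene
Conditions: 2-bromopropane (3 equiv), K2CO3 (3 equiv), DMF, 60 °C
Reagents that add atoms: 2-bromopropane CC(C)Br
Why: Williamson etherification of both phenoxides should proceed cleanly, and isopropyl groups are chosen because they survive the following steps yet can later be removed by BCl3 without loss of the methyl ether.

Step 2
Reactants: 2 2-methoxy-1,3-di(propan-2-yloxy)benzene
Product: 4 4-methoxy-3,5-di(propan-2-yloxy)phenol, via aryl pinacol boronate 3 (not isolated)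
Conditions: [Ir(OMe)(cod)]2 (1.5 mol %), 4,4'-di-tert-butyl-2,2'-bipyridine (3 mol %), B2pin2 (0.6 equiv), THF, 80 °C; then KHSO5 (as Oxone), acetone/H2O, 0 °C to rt
Reagents that add atoms: potassium peroxymonosulfate [K+].[O-]S(=O)(=O)OO
Why: Iridium-catalysed aromatic C–H borylation is governed by sterics and should touch only the C–H bond without an ortho substituent (para to the methoxy group), after which peroxymonosulfate converts the C–B bond into C–OH at the same carbon (one-pot borylation–oxidation).

Step 3
Reactants: 4 4-methoxy-3,5-di(propan-2-yloxy)phenol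
Product: 6 1-[6-hydroxy-3-methoxy-2,4-di(propan-2-yloxy)phenyl]ethanone, via difluoroboron chelate 5 (not isolated)
Conditions: Ac2O (1.5 equiv), BF3·OEt2 (2 equiv), CH2Cl2, 0 °C to rt; then aq NaOAc, EtOH, 50 °C
Reagents that add atoms: acetic anhydride CC(=O)OC(C)=O
Why: Lewis-acid-mediated Friedel–Crafts (Fries-type) acetylation of the electron-rich phenol should occur ortho to the free hydroxyl, the two ortho positions being equivalent by symmetry, to give the boron chelate of the ortho-hydroxy ketone, which buffered aqueous ethanol hydrolyses.

Step 4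
Reactants: 6 1-[6-hydroxy-3-methoxy-2,4-di(propan-2-yloxy)phenyl]ethanone
Product: 8 6-methoxy-5,7-di(propan-2-yloxy)-4H-chromen-4-one, via enaminone 7 (not isolated)
Conditions: Me2NCH(OMe)2 (3 equiv), toluene, 95 °C; evaporate; then conc. HCl, CH2Cl2, rt
Reagents that add atoms: N,N-dimethylformamide dimethyl acetal COC(OC)N(C)C
Why: Condensation of the methyl ketone with the amide acetal gives the (E)-enaminone, and acid then induces conjugate addition of the phenol oxygen and loss of dimethylamine, which closes ring C as the planar pyranone through the O1–C2 bond (the standard enaminone chromone synthesis).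

Step 5
Reactants: 8 6-methoxy-5,7-di(propan-2-yloxy)-4H-chromen-4-one
Product: 9 5,7-dihydroxy-6-methoxy-4H-chromen-4-one
Conditions: BCl3 (3 equiv, 1 M in CH2Cl2), CH2Cl2, −78 to 0 °C; then H2O, 0 °C
Reagents that add atoms: none
Why: BCl3 cleaves secondary alkyl aryl ethers by way of the isopropyl cation at temperatures at which an aryl methyl ether is retained, the chelated C5 ether being the first to go.

Step 6
Reactants: 9 5,7-dihydroxy-6-methoxy-4H-chromen-4-one
Product: 10 5-hydroxy-6-methoxy-7-(methoxymethoxy)-4H-chromen-4-one
Conditions: MOMCl (1.1 equiv), K2CO3 (1.5 equiv), acetone, 0 °C to rt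
Reagents that add atoms: chloromethyl methyl ether COCCl
Why: The C5 hydroxyl is held in a hydrogen bond to the C4 carbonyl and is much less acidic and nucleophilic than the C7 hydroxyl, so one equivalent of the chloromethyl ether with a weak base should alkylate O7 only (Williamson-type acetal formation).

Step 7
Reactants: 10 5-hydroxy-6-methoxy-7-(methoxymethoxy)-4H-chromen-4-one; 11 1-bromo-3-methylbut-2-ene
Product: 12 6-methoxy-7-(methoxymethoxy)-5-[(3-methylbut-2-en-1-yl)oxy]-4H-chromen-4-one
Conditions: K2CO3 (3 equiv), DMF, rt to 45 °C
Reagents that add atoms: none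
Why: With O7 capped the chelated C5 phenol is the only acidic site, and its phenoxide in a dipolar aprotic solvent should undergo SN2 alkylation at oxygen by the primary allylic bromide (Williamson etherification).

Step 8
Reactants: 13 (methoxymethoxy)benzene
Product: 15 chloro[2-(methoxymethoxy)phenyl]zinc, via aryllithium 14 (not isolated)
Conditions: n-BuLi (1.05 equiv), THF, 0 °C to rt; then ZnCl2 (1.1 equiv) in THF, 0 °C; used as a solution
Reagents that add atoms: zinc dichloride Cl[Zn]Cl
Why: The methoxymethoxy group directs lithiation to the ortho position by coordination of butyllithium (directed ortho-metalation), and transmetalation gives a mild arylzinc chloride that tolerates the chromone carbonyl.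

Step 9
Reactants: 12 6-methoxy-7-(methoxymethoxy)-5-[(3-methylbut-2-en-1-yl)oxy]-4H-chromen-4-one; 15 chloro[2-(methoxymethoxy)phenyl]zinc
Product: 18 (2R,3R)-3-hydroxy-6-methoxy-7-(methoxymethoxy)-2-[2-(methoxymethoxy)phenyl]-5-[(3-methylbut-2-en-1-yl)oxy]chroman-4-one, via enol silane 16 (not isolated), via silyloxy ketone 17 (not isolated)
Conditions: 15 (1.5 equiv), Me3SiCl (1.5 equiv), [RhCl(C2H4)2]2 (3.75 mol %), (S)-BINAP (8 mol %), THF, 20 °C; dilute with pentane, cold aq NaHCO3 wash, short pad of Et3N-treated Florisil, concentrate, crude 16 used at once; then dimethyldioxirane (one equiv, acetone solution), CH2Cl2, −78 °C; then citric acid, MeOH, 0 °C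
Reagents that add atoms: dimethyldioxirane CC1(C)OO1
Why: Proposed new method: the aryl group should pass from zinc to the monovalent rhodium–(S)-BINAP chloride, the aryl–rhodium bond should add across the C2=C3 bond of the flat chromone with the aryl group going to C2, and Me3SiCl should silylate the resulting oxa-allyl rhodium enolate at the C4 oxygen, which releases enol silane 16 and returns the rhodium chloride, after which dimethyldioxirane transfers oxygen to C3 of 16, a silyl shift gives ketone 17 and citric acid removes the silyl group. The closest known reaction types are the rhodium–bisphosphine 1,4-addition of arylzinc chlorides in the presence of Me3SiCl to 4-quinolones and 2,3-dihydro-4-pyridones, the rhodium-catalysed 1,4-addition of arylboronic acids to chromones, and the Rubottom oxidation of flavanone enol silanes to trans-3-hydroxyflavanones, and what is new is the arylzinc–silyl chloride addition on a chromone and its union with the oxidation in one telescoped operation. No ring is closed, since ring C is already present as the pyranone, and the C2–C1' bond to ring B and the C3–O bond are the only bonds formed to the skeleton. C2 is set by the chiral bisphosphine, which has to tell apart the two faces of a planar, achiral substrate and should give (2S)-16, and C3 is set by the new C2 aryl group, because the oxidant approaches the enol silane anti to it and so gives the trans (2R,3R) product, the change of descriptor at C2 being only a change of priorities. The step needs face selectivity at C2 (from the ligand), anti delivery of oxygen at C3 (from the C2 aryl group, backed by the greater stability of the trans isomer) and oxidation of the enol silane in preference to the prenyl ether alkene, which the far higher electron density of the silyloxy alkene, one equivalent of oxidant and −78 °C should secure. Silyl trapping also prevents the flavanone enolate from opening to the chalcone by β-elimination of the O1 phenoxide, and chromone 12 has no acidic hydrogen to quench the arylzinc reagent.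

Step 10
Reactants: 18 (2R,3R)-3-hydroxy-6-methoxy-7-(methoxymethoxy)-2-[2-(methoxymethoxy)phenyl]-5-[(3-methylbut-2-en-1-yl)oxy]chroman-4-one
Product: 21 (2R,3R)-3,5-dihydroxy-6-methoxy-7-(methoxymethoxy)-2-[2-(methoxymethoxy)phenyl]-8-(3-methylbut-2-en-1-yl)chroman-4-one, via C6 ortho-dienone 19 (not isolated), via C8 para-dienone 20 (not isolated)
Conditions: Eu(fod)3 (10 mol %), NaHCO3 (solid), PhCl, 75 °C
Reagents that add atoms: none
Why: Trivalent europium bound to the C4 carbonyl and O5 should accelerate the aromatic Claisen rearrangement of the prenyl ether to the ortho carbon C6, and because C6 carries the methoxy group and cannot rearomatise, the 1,1-dimethylallyl group moves on by a Cope rearrangement to C8 (para), where enolisation restores ring A and frees the C5 hydroxyl; the type is known for 5-prenyloxyflavonoids and for allyl ethers of 2,6-dimethoxyphenols, and the near-neutral conditions should leave C2 and C3 untouched.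

Step 11
Reactants: 21 (2R,3R)-3,5-dihydroxy-6-methoxy-7-(methoxymethoxy)-2-[2-(methoxymethoxy)phenyl]-8-(3-methylbut-2-en-1-yl)chroman-4-one
Product: 22 Floranol, (2R,3R)-3,5,7-trihydroxy-2-(2-hydroxyphenyl)-6-methoxy-8-(3-methylbut-2-en-1-yl)chroman-4-one
Conditions: 3 M aq HCl/MeOH (1:5), rt, short reaction time
Reagents that add atoms: none
Why: Acid-catalysed methanolysis of the two aryl methoxymethyl acetals (transacetalisation to dimethoxymethane) is fast at room temperature, and short exposure to dilute acid should leave the prenyl double bond, the trans-2,3 arrangement and the methyl ether unchanged.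

**Compound list**

1 | 2-methoxybenzene-1,3-diol | COc1c(O)cccc1O | starting material
2 | 2-methoxy-1,3-di(propan-2-yloxy)benzene | COc1c(OC(C)C)cccc1OC(C)C | intermediate
3 | 2-[4-methoxy-3,5-di(propan-2-yloxy)phenyl]-4,4,5,5-tetramethyl-1,3,2-dioxaborolane | COc1c(OC(C)C)cc(B2OC(C)(C)C(C)(C)O2)cc1OC(C)C | intermediate
4 | 4-methoxy-3,5-di(propan-2-yloxy)phenol | COc1c(OC(C)C)cc(O)cc1OC(C)C | intermediate
5 | difluoroboron chelate of ketone 6 (O,O-bound BF2 bridging the phenol oxygen and the acetyl oxygen) | CC1=[O+][B-](F)(F)Oc2cc(OC(C)C)c(OC)c(OC(C)C)c12 | intermediate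
6 | 1-[6-hydroxy-3-methoxy-2,4-di(propan-2-yloxy)phenyl]ethanone | CC(=O)c1c(O)cc(OC(C)C)c(OC)c1OC(C)C | intermediate
7 | (E)-3-(dimethylamino)-1-[6-hydroxy-3-methoxy-2,4-di(propan-2-yloxy)phenyl]prop-2-en-1-one | CN(C)/C=C/C(=O)c1c(O)cc(OC(C)C)c(OC)c1OC(C)C | intermediate
8 | 6-methoxy-5,7-di(propan-2-yloxy)-4H-chromen-4-one | COc1c(OC(C)C)cc2occc(=O)c2c1OC(C)C | intermediate
9 | 5,7-dihydroxy-6-methoxy-4H-chromen-4-one | COc1c(O)cc2occc(=O)c2c1O | intermediate
10 | 5-hydroxy-6-methoxy-7-(methoxymethoxy)-4H-chromen-4-one | COCOc1cc2occc(=O)c2c(O)c1OC | intermediate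
11 | 1-bromo-3-methylbut-2-ene (prenyl bromide) | CC(C)=CCBr | starting material
12 | 6-methoxy-7-(methoxymethoxy)-5-[(3-methylbut-2-en-1-yl)oxy]-4H-chromen-4-one | COCOc1cc2occc(=O)c2c(OCC=C(C)C)c1OC | intermediate
13 | (methoxymethoxy)benzene | COCOc1ccccc1 | starting material
14 | [2-(methoxymethoxy)phenyl]lithium | COCOc1ccccc1[Li] | intermediate
15 | chloro[2-(methoxymethoxy)phenyl]zinc | COCOc1ccccc1[Zn]Cl | intermediate
16 | trimethyl({(2S)-6-methoxy-7-(methoxymethoxy)-2-[2-(methoxymethoxy)phenyl]-5-[(3-methylbut-2-en-1-yl)oxy]-2H-chromen-4-yl}oxy)silane | COc1c(OCOC)cc2c(c1OCC=C(C)C)C(O[Si](C)(C)C)=C[C@@H](c1ccccc1OCOC)O2 | intermediate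
17 | (2R,3R)-6-methoxy-7-(methoxymethoxy)-2-[2-(methoxymethoxy)phenyl]-5-[(3-methylbut-2-en-1-yl)oxy]-3-[(trimethylsilyl)oxy]chroman-4-one | COc1c(OCOC)cc2c(c1OCC=C(C)C)C(=O)[C@H](O[Si](C)(C)C)[C@@H](c1ccccc1OCOC)O2 | intermediate
18 | (2R,3R)-3-hydroxy-6-methoxy-7-(methoxymethoxy)-2-[2-(methoxymethoxy)phenyl]-5-[(3-methylbut-2-en-1-yl)oxy]chroman-4-one | COc1c(OCOC)cc2c(c1OCC=C(C)C)C(=O)[C@H](O)[C@@H](c1ccccc1OCOC)O2 | intermediate
19 | (2R,3R)-3-hydroxy-6-methoxy-7-(methoxymethoxy)-2-[2-(methoxymethoxy)phenyl]-6-(2-methylbut-3-en-2-yl)-2,3-dihydro-4H-chromene-4,5(6H)-dione (either configuration at C6) | COC1(C(C)(C)C=C)C(OCOC)=CC2=C(C1=O)C(=O)[C@H](O)[C@@H](c1ccccc1OCOC)O2 | intermediate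
20 | (2R,3R)-3-hydroxy-6-methoxy-7-(methoxymethoxy)-2-[2-(methoxymethoxy)phenyl]-8-(3-methylbut-2-en-1-yl)-2,3-dihydro-4H-chromene-4,5(8H)-dione (either configuration at C8) | COC1=C(OCOC)C(CC=C(C)C)C2=C(C1=O)C(=O)[C@H](O)[C@@H](c1ccccc1OCOC)O2 | intermediate
21 | (2R,3R)-3,5-dihydroxy-6-methoxy-7-(methoxymethoxy)-2-[2-(methoxymethoxy)phenyl]-8-(3-methylbut-2-en-1-yl)chroman-4-one | COc1c(OCOC)c(CC=C(C)C)c2c(c1O)C(=O)[C@H](O)[C@@H](c1ccccc1OCOC)O2 | intermediate
22 | Floranol, (2R,3R)-3,5,7-trihydroxy-2-(2-hydroxyphenyl)-6-methoxy-8-(3-methylbut-2-en-1-yl)chroman-4-one | COc1c(O)c(CC=C(C)C)c2c(c1O)C(=O)[C@H](O)[C@@H](c1ccccc1O)O2 | target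

**Step count and risks**

Total step count: 11. Longest linear sequence: 10 steps (1 to 22 through steps 1–7 and 9–11); step 8 is a one-step branch.

Steps most likely to fail:

1. Step 9 (carries the new-method label).
   - What may go wrong: aryl transfer and insertion may be slow or incomplete, because the peri prenyloxy group at C5 and the ortho substituent of the aryl group both crowd C2. Face discrimination may be weak for the same reason. The enol silane may hydrolyse before it is oxidised. Oxygen may be transferred to the prenyl ether double bond in competition with the enol silane.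
   - Fallback (known chemistry in separate operations), setting out from chromone 12 and aryllithium 14 and coming back at 18: 14 is trapped with B(OiPr)3 and hydrolysed to [2-(methoxymethoxy)phenyl]boronic acid F1. F1 is added to 12 by the established rhodium–chiral bisphosphine asymmetric 1,4-addition of arylboronic acids to chromones ([Rh(OH)(cod)]2, an (S)-configured biaryl bisphosphine, toluene/H2O, rt) to give (2S)-6-methoxy-7-(methoxymethoxy)-2-[2-(methoxymethoxy)phenyl]-5-[(3-methylbut-2-en-1-yl)oxy]chroman-4-one F2, which is isolated so that its enantiomeric purity can be checked. Soft enolisation of F2 (Me3SiOTf, Et3N, CH2Cl2, 0 °C), which avoids a free enolate, gives enol silane 16. This is oxidised with dimethyldioxirane as in step 9, through 17, to 18.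

2. Step 10.
   - What may go wrong: the first sigmatropic shift has to deliver the prenyl group to a carbon that already bears a methoxy group. Ionisation of the chelated allylic ether (loss of the prenyl group) or stalling at the dienone stage may compete. Prolonged heating with a Lewis acid may open ring C and erode the configuration at C2.
   - Fallback (C8–C bond by cross-coupling instead of sigmatropic relay), setting out from 18 and coming back at 21: the O5 prenyl group is removed under neutral conditions (Pd(PPh3)4 cat., morpholine, THF, 40 °C) to give (2R,3R)-3,5-dihydroxy-6-methoxy-7-(methoxymethoxy)-2-[2-(methoxymethoxy)phenyl]chroman-4-one F3. This is also the material that a failed rearrangement would be expected to leave. Iodination of F3 with N-iodosuccinimide in DMF at 0 °C should occur at C8, the only free position of ring A and para to the free C5 hydroxyl, to give (2R,3R)-3,5-dihydroxy-8-iodo-6-methoxy-7-(methoxymethoxy)-2-[2-(methoxymethoxy)phenyl]chroman-4-one F4. Stille coupling of F4 with tributyl(3-methylbut-2-en-1-yl)stannane (Pd(PPh3)4, DMF, 80 °C, neutral) then gives 21.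

3. Step 3.
   - What may go wrong: acylative or Lewis-acid cleavage of an isopropyl ether, above all the one that ends up next to the new carbonyl, may compete with C-acylation. Under conditions mild enough to spare the ethers the reaction may stop at the aryl acetate.
   - Fallback (anionic acylation by directed ortho-metalation instead of electrophilic substitution), setting out from 4 and coming back at 6: phenol 4 is converted with MOMCl and NaH in THF into 2-methoxy-5-(methoxymethoxy)-1,3-di(propan-2-yloxy)benzene F5. Lithiation with n-BuLi in THF at 0 °C, at either of the two equivalent positions flanked by the acetal and an isopropoxy group, gives [3-methoxy-6-(methoxymethoxy)-2,4-di(propan-2-yloxy)phenyl]lithium F6. Acylation of F6 with N-methoxy-N-methylacetamide gives 1-[3-methoxy-6-(methoxymethoxy)-2,4-di(propan-2-yloxy)phenyl]ethanone F7. Brief treatment of F7 with dilute HCl in MeOH at rt removes the acetal and gives 6.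

**Further compounds**

F1 | step 9 | [2-(methoxymethoxy)phenyl]boronic acid | COCOc1ccccc1B(O)O
F2 | step 9 | (2S)-6-methoxy-7-(methoxymethoxy)-2-[2-(methoxymethoxy)phenyl]-5-[(3-methylbut-2-en-1-yl)oxy]chroman-4-one | COc1c(OCOC)cc2c(c1OCC=C(C)C)C(=O)C[C@@H](c1ccccc1OCOC)O2
F3 | step 10 | (2R,3R)-3,5-dihydroxy-6-methoxy-7-(methoxymethoxy)-2-[2-(methoxymethoxy)phenyl]chroman-4-one | COc1c(OCOC)cc2c(c1O)C(=O)[C@H](O)[C@@H](c1ccccc1OCOC)O2
F4 | step 10 | (2R,3R)-3,5-dihydroxy-8-iodo-6-methoxy-7-(methoxymethoxy)-2-[2-(methoxymethoxy)phenyl]chroman-4-one | COc1c(OCOC)c(I)c2c(c1O)C(=O)[C@H](O)[C@@H](c1ccccc1OCOC)O2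
F5 | step 3 | 2-methoxy-5-(methoxymethoxy)-1,3-di(propan-2-yloxy)benzene | COCOc1cc(OC(C)C)c(OC)c(OC(C)C)c1
F6 | step 3 | [3-methoxy-6-(methoxymethoxy)-2,4-di(propan-2-yloxy)phenyl]lithium | COCOc1cc(OC(C)C)c(OC)c(OC(C)C)c1[Li]
F7 | step 3 | 1-[3-methoxy-6-(methoxymethoxy)-2,4-di(propan-2-yloxy)phenyl]ethanone | CC(=O)c1c(OCOC)cc(OC(C)C)c(OC)c1OC(C)C
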